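Follow one enzyme molecule round its cycle and time each lap.

all flasks: free enzyme 22 µM
- gamma: starting material 0.10 M; second substrate 0.105 M; run made earlier
- beta: starting material 0.050 M; second substrate 0.105 M; run made earlier
- zeta: starting material 0.20 M; second substrate 0.105 M; run made earlier
- alpha: starting material 0.10 M; second substrate 0.052 M; run made earlier
- east: starting material 0.10 M; second substrate 0.105 M; one stirred flow tank at steady state, fed with the mixture as stated, mean residence time 3.0 min
- north-east: starting material 0.10 M (fed, over 2.40 min); second substrate 0.105 M; all but starting material at the start; starting material goes in evenly over 2.40 min, the run ends at 3.0 min; time 3.0 min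
- south-east: starting material 0.10 M; second substrate 0.105 M; a closed flask charged with all of it at once and left for 3.0 min; time 3.0 min
- south: starting material 0.10 M; second substrate 0.105 M; one stirred flow tank at steady state, fed with the mixture as stated, mean residence time 15.0 min

- gamma (time / min: target / %): 0.417: 13.4; 0.833: 27.1; 1.33: 41.3; 1.50: 45.7; 2.00: 58.6; 2.50: 68.7; 3.00: 78.8
- beta (time / min: target / %): 0.250: 12.8; 0.417: 21.7; 0.667: 32.4; 1.00: 46.5; 1.50: 64.2; 2.50: 86.2; 4.00: 96.4
- zeta (time / min: target / %): 0.250: 4.3; 0.417: 8.1; 0.667: 12.7; 1.00: 18.6; 1.50: 27.0; 2.50: 43.1; 4.00: 52.8
- alpha (time / min: target / %): 0.333: 10.2; 0.833: 24.6; 1.50: 39.0; 2.50: 51.1; 4.00: 51.6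

(scatter of a reading: 0.5 percentage points)

- the stated concentrations are those of everything mixed, before any reaction; amounts are the same in each set-up
- the feed brings no volume worth counting
- the earlier runs were made in a closed, stirred flask

- the set-up with the highest amount of target at the outlet or at the end, in percent of the starting material put in ("none" if the first two lie within 2 percentage points) (east / north-east / south-east / south / none)
- amount of target at the outlet or at the end, in percent of the starting material put in, east
- amount of target at the outlet or at the end, in percent of the starting material put in, north-east
- amount of target at the outlet or at the end, in percent of the starting material put in, south-east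
- amount of target at the outlet or at the end, in percent of the starting material put in, south

Each lap takes up one starting material and one second substrate and gives one target. The zeta run fits this: at 4.00 min it reads 0.106 M of target against 0.105 M of second substrate. In the set-ups asked about, starting material is the limiting reagent.

In the gamma run, the reading at 0.833 min gives a lap of 40.6 ms. This lap time, the enzyme charge divided by the rate of making target, is what I carry. The alpha run, with half the second substrate, reads 44.7 ms. The beta run reads 50.7 ms and the zeta run 35.5 ms.

I split a lap into a fixed part and two waits, each growing as the inverse of its concentration. At the charge, these readings give a wait of 10.2 ms for starting material and 4.05 ms for second substrate. That leaves a fixed part of 26.4 ms. These laps are averages over each run so far and carry the scatter of the readings, so the split is an estimate.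

A tank at steady state holds the outlet mixture, so it runs at the outlet's lap. The yield is then the enzyme charge times the residence time, divided by the lap and the charge of starting material. For the east tank I try 63.7 %. The lap there is 64.6 ms, which returns 61.3 %. A higher trial lengthens the lap and lowers the return, so the east yield lies between the two, and I take the middle, 62.5 %.

The south-east flask repeats the gamma run, which reads 78.8 % at 3.00 min. At an outlet of that same yield the south tank allows a lap of 251 ms, while the enzyme needs 90.5 ms. The allowed lap in the south tank is longer than the needed one, so I expect the south outlet above that reading.

The forecast names south as best, with 64.8 %, 62 %, 79 % and 93.5 % for east, north-east, south-east and south, on the ground that “A ping-pong-style form fits”; its east figure stands above mine.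

The flask gives 63.5 %, 61.1 %, 77.2 % and 93.0 % in that order, so south is best.

    starting material + free enzyme ⇌ first complex (K = 20.0 /M, k = 43000 /M/s)
    first complex ⇌ loaded enzyme + first product (K = 1.40 M, k = 51.0 /s)
    second substrate + loaded enzyme ⇌ second complex (K = 22.0 /M, k = 20000 /M/s)
    second complex → free enzyme + target (k = 160 /s)

The east outlet implies a lap of 62.3 ms, and my lap at that outlet is 64.5 ms. The south tank's outlet implies 213 ms, and my lap there is 208 ms. In the scheme, first complex goes on to loaded enzyme more slowly than second complex gives target, and far more slowly than starting material binds at its charge. The reciprocals of those two forward constants are 19.6 ms and 6.25 ms.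

The data are simulated with constants of no real substance.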